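**Plan**
1. Cuts: undoing the final hydrogenation restores the C3–C4 alkenes of both pyrans and two O-benzyl groups. Each pyran is then cut at aryl–C4 (C4–C4a) and at O1–C2, so both C5 units return to 1,1-dimethylpropargyl ethers on O-4' and O-4. Those ether C–O bonds lead back to phloretin.
2. Feature: O1 of each pyran sits on an aryl carbon with two equivalent ortho CH carbons. C3'/C5' of ring A mirror each other across the C1'–C4' acyl axis when O-2' and O-6' carry the same group. C3/C5 of ring B are equivalent because that ring is 1,4-disubstituted.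
3. Forward: rings A and B and the three-carbon ketone chain arrive together in phloretin. O-4'/O-4 are propargylated and O-2'/O-6' benzylated, both pyran rings close together in one thermal step, and one hydrogenation ends the route.
4. Stereochemistry: the target has no stereocentre and no stereogenic alkene (each C2 bears two methyl groups), so nothing has to be set.

Key step: step 3

Remark: the target SMILES carries no stereodescriptor and the molecule is achiral, so the constitution alone defines the compound. Primed locants denote the acyl-bearing ring A, unprimed locants ring B, and O1/C2/C3/C4/C4a are chroman locants.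

Step 1
Reactants: 1 phloretin; 2 3-chloro-3-methylbut-1-yne
Product: 3 1-{2,6-dihydroxy-4-[(2-methylbut-3-yn-2-yl)oxy]phenyl}-3-{4-[(2-methylbut-3-yn-2-yl)oxy]phenyl}propan-1-one
Conditions: 2 (2.2 equiv), CuCl2·2H2O (1 mol %), DBU (3.2 equiv), MeCN, 0 °C, Ar
Reagents that add atoms: none
Why: Copper-catalysed propargylic etherification of phenols with a tertiary propargyl chloride (phenoxide attack on a copper-acetylide-stabilised propargyl cation) should pick O-4', the most acidic hydroxyl, and O-4, the most nucleophilic and least hindered one, because O-2' and O-6' are hydrogen-bonded to the ketone and crowded by the acyl chain against a tertiary electrophile, and the 0 °C temperature keeps the new ring A ether from rearranging while its neighbours are still free.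

Step 2
Reactants: 3 the 4,4'-bis(propargyl) ether of phloretin
Product: 4 1-{2,6-bis(benzyloxy)-4-[(2-methylbut-3-yn-2-yl)oxy]phenyl}-3-{4-[(2-methylbut-3-yn-2-yl)oxy]phenyl}propan-1-one
Conditions: BnBr (2.6 equiv), Cs2CO3 (3 equiv), TBAI (cat.), DMF, rt
Reagents that add atoms: benzyl bromide, BrCc1ccccc1
Why: Williamson etherification with caesium phenoxides in DMF is strong enough to alkylate both chelated hydroxyls at room temperature, where the propargyl ethers, the terminal alkynes and the ketone are untouched, and two identical benzyl groups keep ring A symmetric, remove the neighbouring nucleophilic oxygens and can leave later under hydrogen without any acid.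

Step 3
Reactants: 4 the 2',6'-di-O-benzyl 4,4'-bis(1,1-dimethylpropargyl) ether
Product: 7 1-[5,7-bis(benzyloxy)-2,2-dimethyl-2H-chromen-6-yl]-3-(2,2-dimethyl-2H-chromen-6-yl)propan-1-one, via bis(allenylphenol) 5 (not isolated), via bis(ortho-quinone methide) 6 (not isolated)
Conditions: PhNEt2 (degassed, dilute), 190 °C, Ar
Reagents that add atoms: none
Why: Each aryl 1,1-dimethylpropargyl ether undergoes a thermal aromatic propargyl Claisen [3,3] shift that breaks O–CMe2 and joins the alkyne terminus to an ortho carbon (the future C4–C4a bond), and tautomerisation restores the phenol as allenylphenol 5. A 1,5-hydrogen shift from the phenolic OH to the central allene carbon then gives ortho-quinone methide 6, a 1-oxatriene. Both pyran rings close in the same mode, a thermal disrotatory oxa-6π electrocyclisation that re-forms O1–C2 and rearomatises the carbocycle. This is the classical thermal conversion of aryl 1,1-dimethylpropargyl ethers into 2,2-dimethyl-2H-chromenes, run here at two independent sites of one molecule, in which the geminal methyl groups lower the barrier of the [3,3] step and the absence of a strong base keeps 5 away from the five-ring closure that leads to benzofurans. Only regioselectivity is needed: C3'/C5' are interchanged by the mirror plane through C1'–C4' because O-2' and O-6' both carry benzyl, C3/C5 are equivalent by para substitution, and the benzylated ring A oxygens have no proton to shift and cannot add to the quinone methide, so closure can use only O-4' and the pyran oxygen ends para to the ketone. No stereocentre is created, since each C2 bears two methyl groups.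

Step 4
Reactants: 7 the dibenzyl bis(chromene)
Product: 8 1-(5,7-dihydroxy-2,2-dimethylchroman-6-yl)-3-(2,2-dimethylchroman-6-yl)propan-1-one (target)
Conditions: H2 (1 atm), 10% Pd/C, EtOAc–EtOH, rt
Reagents that add atoms: none
Why: Heterogeneous catalytic hydrogenation saturates the two cis-disubstituted styrene-type alkenes and hydrogenolyses both aryl benzyl ethers in the same flask, while the electron-rich, doubly ortho-oxygenated aryl ketone (chelated as the phenols appear) and the tertiary alkyl aryl ether bonds of the chromans are not attacked at 1 atm, so no acid ever meets the chromans and the pyran oxygen cannot move to O-2'.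

**Compound list**
1 | phloretin | O=C(CCc1ccc(O)cc1)c1c(O)cc(O)cc1O | starting material
2 | 3-chloro-3-methylbut-1-yne | C#CC(C)(C)Cl | starting material
3 | 1-{2,6-dihydroxy-4-[(2-methylbut-3-yn-2-yl)oxy]phenyl}-3-{4-[(2-methylbut-3-yn-2-yl)oxy]phenyl}propan-1-one | C#CC(C)(C)Oc1ccc(CCC(=O)c2c(O)cc(OC(C)(C)C#C)cc2O)cc1 | intermediate
4 | 1-{2,6-bis(benzyloxy)-4-[(2-methylbut-3-yn-2-yl)oxy]phenyl}-3-{4-[(2-methylbut-3-yn-2-yl)oxy]phenyl}propan-1-one (key-step precursor) | C#CC(C)(C)Oc1ccc(CCC(=O)c2c(OCc3ccccc3)cc(OC(C)(C)C#C)cc2OCc4ccccc4)cc1 | intermediate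
5 | bis(allenylphenol), both halves drawn at the same stage: 1-[2,6-bis(benzyloxy)-4-hydroxy-3-(3-methylbuta-1,2-dien-1-yl)phenyl]-3-[4-hydroxy-3-(3-methylbuta-1,2-dien-1-yl)phenyl]propan-1-one | CC(C)=C=Cc1cc(CCC(=O)c2c(OCc3ccccc3)cc(O)c(C=C=C(C)C)c2OCc4ccccc4)ccc1O | intermediate
6 | bis(ortho-quinone methide), both halves drawn at the same stage: each ring is a 6-(3-methylbut-2-en-1-ylidene)cyclohexa-2,4-dien-1-one, ring A still carrying both benzyloxy groups and the acyl chain | CC(C)=CC=C1C=C(CCC(=O)C2=C(OCc3ccccc3)C(=CC=C(C)C)C(=O)C=C2OCc4ccccc4)C=CC1=O | intermediate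
7 | 1-[5,7-bis(benzyloxy)-2,2-dimethyl-2H-chromen-6-yl]-3-(2,2-dimethyl-2H-chromen-6-yl)propan-1-one (key-step product) | CC1(C)C=Cc2cc(CCC(=O)c3c(OCc5ccccc5)cc4c(c3OCc6ccccc6)C=CC(C)(C)O4)ccc2O1 | intermediate
8 | 1-(5,7-dihydroxy-2,2-dimethylchroman-6-yl)-3-(2,2-dimethylchroman-6-yl)propan-1-one, achiral | CC1(C)CCc2cc(CCC(=O)c3c(O)cc4c(c3O)CCC(C)(C)O4)ccc2O1 | target

Total step count: 4. Longest linear sequence: 4 steps (from phloretin).

**Steps most likely to fail**

Step 1. The ring A ortho-hydroxyls become the more acidic sites once O-4' is etherified. Together with the electron-rich carbons C3'/C5', they may compete with the ring B hydroxyl for the propargyl electrophile, which would cause over-etherification, C-alkylation or incomplete reaction at O-4. The fallback builds the skeleton convergently, so that each phenol is etherified on its own fragment and never competes with the other ring. It sets out from 2 and comes back at 8.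
- Purchased 4-hydroxybenzaldehyde and 2 under the copper/DBU conditions give 4-[(2-methylbut-3-yn-2-yl)oxy]benzaldehyde F1.
- Purchased 2,4,6-trihydroxyacetophenone with one equivalent each of 2 and base gives 1-{2,6-dihydroxy-4-[(2-methylbut-3-yn-2-yl)oxy]phenyl}ethanone F2.
- F2 is benzylated as in step 2 to 1-{2,6-bis(benzyloxy)-4-[(2-methylbut-3-yn-2-yl)oxy]phenyl}ethanone F3.
- A Claisen–Schmidt condensation of F3 with F1 (KOH, EtOH, rt) gives the (E)-chalcone bis(propargyl) ether F4.
- The same double thermal cascade (PhNEt2, 190 °C) turns F4 into the (E)-chalcone bis(chromene) F5.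
- H2 over Pd/C then saturates three alkenes and removes both benzyl groups to give 8.

Step 3. The two ethers may rearrange at unequal rates, so the ring that closes first is exposed to long heating and may oligomerise. The tertiary ethers may also lose their C5 unit by thermal elimination before the [3,3] shift. The fallback replaces the propargyl Claisen/electrocyclisation by an allyl Claisen/hydroalkoxylation sequence. It sets out from 4 and comes back at 8.
- Semi-hydrogenation of both alkynes (H2, Lindlar catalyst, quinoline, EtOAc) gives the bis(2-methylbut-3-en-2-yl) ether F6.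
- The aromatic allyl Claisen rearrangement has the lower barrier. In PhNEt2 at about 150 °C it carries each unit with allylic inversion to the same equivalent ortho carbons and gives the bis(ortho-prenyl)phenol F7.
- Acid-catalysed Markovnikov hydroalkoxylation (Amberlyst 15, CH2Cl2, rt) closes both rings, with only O-4' and O-4 bearing a proton, to give the dibenzyl bis(chroman) F8.
- Hydrogenolysis of F8 (H2, Pd/C) gives 8.

Step 2. Alkylation of the second chelated hydroxyl may be slow and ring A may be C-benzylated. If heat is then applied, the ring A ether may shift early while a neighbouring oxygen is still free, which would scramble the closing oxygen. The fallback reverses the order, so the heat-sensitive ethers are installed last and exhaustively. It sets out from 1 and comes back at 4.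
- Pivaloyl chloride (2.1 equiv), Et3N, CH2Cl2, 0 °C acylates the two unchelated hydroxyls to 4,4'-di-O-pivaloylphloretin F9.
- BnBr, K2CO3, DMF, 60 °C (heat is now harmless) gives 2',6'-di-O-benzyl-4,4'-di-O-pivaloylphloretin F10.
- K2CO3 in MeOH frees 2',6'-di-O-benzylphloretin F11.
- The only two hydroxyls of F11 are etherified with excess 2 under the copper/DBU conditions to give 4.

**Further compounds**
F1 | step 1 | 4-[(2-methylbut-3-yn-2-yl)oxy]benzaldehyde | C#CC(C)(C)Oc1ccc(C=O)cc1
F2 | step 1 | 1-{2,6-dihydroxy-4-[(2-methylbut-3-yn-2-yl)oxy]phenyl}ethanone | CC(=O)c1c(O)cc(OC(C)(C)C#C)cc1O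
F3 | step 1 | 1-{2,6-bis(benzyloxy)-4-[(2-methylbut-3-yn-2-yl)oxy]phenyl}ethanone | CC(=O)c1c(OCc2ccccc2)cc(OC(C)(C)C#C)cc1OCc3ccccc3
F4 | step 1 | (E)-1-{2,6-bis(benzyloxy)-4-[(2-methylbut-3-yn-2-yl)oxy]phenyl}-3-{4-[(2-methylbut-3-yn-2-yl)oxy]phenyl}prop-2-en-1-one | C#CC(C)(C)Oc1ccc(/C=C/C(=O)c2c(OCc3ccccc3)cc(OC(C)(C)C#C)cc2OCc4ccccc4)cc1
F5 | step 1 | (E)-1-[5,7-bis(benzyloxy)-2,2-dimethyl-2H-chromen-6-yl]-3-(2,2-dimethyl-2H-chromen-6-yl)prop-2-en-1-one | CC1(C)C=Cc2cc(/C=C/C(=O)c3c(OCc5ccccc5)cc4c(c3OCc6ccccc6)C=CC(C)(C)O4)ccc2O1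
F6 | step 3 | 1-{2,6-bis(benzyloxy)-4-[(2-methylbut-3-en-2-yl)oxy]phenyl}-3-{4-[(2-methylbut-3-en-2-yl)oxy]phenyl}propan-1-one | C=CC(C)(C)Oc1ccc(CCC(=O)c2c(OCc3ccccc3)cc(OC(C)(C)C=C)cc2OCc4ccccc4)cc1
F7 | step 3 | 1-[2,6-bis(benzyloxy)-4-hydroxy-3-(3-methylbut-2-en-1-yl)phenyl]-3-[4-hydroxy-3-(3-methylbut-2-en-1-yl)phenyl]propan-1-one | CC(C)=CCc1cc(CCC(=O)c2c(OCc3ccccc3)cc(O)c(CC=C(C)C)c2OCc4ccccc4)ccc1O
F8 | step 3 | 1-[5,7-bis(benzyloxy)-2,2-dimethylchroman-6-yl]-3-(2,2-dimethylchroman-6-yl)propan-1-one | CC1(C)CCc2cc(CCC(=O)c3c(OCc5ccccc5)cc4c(c3OCc6ccccc6)CCC(C)(C)O4)ccc2O1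
F9 | step 2 | 4,4'-di-O-pivaloylphloretin | CC(C)(C)C(=O)Oc1ccc(CCC(=O)c2c(O)cc(OC(=O)C(C)(C)C)cc2O)cc1
F10 | step 2 | 2',6'-di-O-benzyl-4,4'-di-O-pivaloylphloretin | CC(C)(C)C(=O)Oc1ccc(CCC(=O)c2c(OCc3ccccc3)cc(OC(=O)C(C)(C)C)cc2OCc4ccccc4)cc1
F11 | step 2 | 2',6'-di-O-benzylphloretin | O=C(CCc1ccc(O)cc1)c2c(OCc3ccccc3)cc(O)cc2OCc4ccccc4
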